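**Retrosynthetic overview**

1. Target 24 ⇐ furan diol 21 (step 15). The oxolane C9–C11–C12–C13–O is closed last: the 3-alkylfuran is dearomatised with singlet oxygen to the butenolide, and O9 then adds 5-exo-trig to C13. This is possible because the C9 tertiary hydroxyl is 1,4 to furan C3 (= C13) through C11–C12, and the furan ring already holds the five atoms C13–C14–C15–O–C16 of the spiro-lactone.
2. 21 ⇐ vinyl triflate 14 + 3-vinylfuran 16: B-alkyl Suzuki–Miyaura union at C9–C11, then α-face dihydroxylation (C9–O), oxidation, and α-face methyl addition at C8.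
3. 14 ⇐ keto lactone 13 ⇐ Δ5 keto ester 7: hydroboration, oxidation, α-face reduction and 1,3-diaxial lactonisation give the 19,6β-lactone.
4. 7 ⇐ achiral enoate dione 5 by a desymmetrising copper hydride reductive aldol (closes ring A, sets C4 and C10) ⇐ dione 1, acrolein 2, ylide 4.
5. Ring order: ring B (bought in 1) → ring A (step 3) → 19,6-lactone (step 8) → furan as latent 15,16-lactone (bought in 15) → oxolane (step 15).

Key step: step 15

Remark: labdane numbering is used for the core; β is the face of the C10 methyl group (C20), α the opposite face.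
Assumption: the (R)-bisphosphine in step 3 is taken to give the sense drawn; if this is reversed, its antipode is used. The enantiomer of the organocatalyst that gives 13S is used in step 15.

**Route**

Step 1
Reactants: 1 2-methylcyclohexane-1,3-dione; 2 acrolein
Product: 3 3-(1-methyl-2,6-dioxocyclohexyl)propanal
Conditions: H2O, rt
Reagents that add atoms: none
Why: Michael addition of the dione enol to acrolein gives the C-alkylated aldehyde; the new quaternary carbon (future C10) is still prochiral, so no stereocentre is formed.

Step 2
Reactants: 3 3-(1-methyl-2,6-dioxocyclohexyl)propanal; 4 ethyl 2-(triphenylphosphoranylidene)propanoate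
Product: 5 ethyl (E)-2-methyl-5-(1-methyl-2,6-dioxocyclohexyl)pent-2-enoate
Conditions: toluene, 60 °C
Reagents that add atoms: none
Why: Wittig olefination with the stabilised ylide is selective for the aldehyde over the hindered ring ketones and should give the E trisubstituted enoate.

Step 3
Reactants: 5 ethyl (E)-2-methyl-5-(1-methyl-2,6-dioxocyclohexyl)pent-2-enoate
Product: 6 cis-fused ketol ester (4β-CO2Et; 4α-Me; 5β-OH; 10β-Me; 9-oxo)
Conditions: Cu(OAc)2·H2O (5 mol %), (R)-DTBM-SEGPHOS [(R)-5,5'-bis{di(3,5-di-tert-butyl-4-methoxyphenyl)phosphino}-4,4'-bi-1,3-benzodioxole] (5 mol %), (Me2HSi)2O, THF, 0 °C; then 1 M HCl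
Reagents that add atoms: none
Why: Copper hydride formed from Cu(OAc)2, the bisphosphine and the silane reduces the enoate 1,4, and the copper enolate adds to one of the two enantiotopic ring ketones (desymmetrising reductive aldol cyclisation, 6-exo-trig, closing ring A); the chiral ligand selects the ketone and so sets C10, and the chelated chair-like transition state to the cis-fused ketol places the ester syn to the new hydroxyl and to the C10 methyl, which sets C4 and the transient C5 carbinol.

Step 4
Reactants: 6 cis-fused ketol ester
Product: 7 Δ5 keto ester (4β-CO2Et; 4α-Me; 10β-Me; 9-oxo)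
Conditions: Burgess reagent [methyl N-(triethylammoniosulfonyl)carbamate], toluene, 70 °C
Reagents that add atoms: none
Why: Syn-elimination of the tertiary alcohol (Burgess dehydration) can only run toward C6 because C4 and C10 are quaternary, and it avoids a free C5 cation and hence skeletal rearrangement.

Step 5
Reactants: 7 Δ5 keto ester
Product: 8 Δ5 ester with the C9 ketone as its ethylene ketal
Conditions: HOCH2CH2OH, pyridinium p-toluenesulfonate (cat.), benzene, reflux, water removal
Reagents that add atoms: ethane-1,2-diol (OCCO)
Why: Acid-catalysed ketalisation masks the C9 ketone against borane and borohydride; the isolated olefin and the quaternary centres are untouched.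

Step 6
Reactants: 8 ketal of the Δ5 ester
Product: 9 6α-alcohol (5α-H; trans ring fusion)
Conditions: BH3·THF, THF, 0 °C to rt; then NaOH, H2O2
Reagents that add atoms: hydrogen peroxide (OO)
Why: Hydroboration–oxidation adds H and OH syn from the α face, because the β face carries the C4 ester and the C10 methyl; this places H at C5 α (trans-decalin) and OH at C6 in the anti-Markovnikov sense.

Step 7
Reactants: 9 6α-alcohol
Product: 10 6-ketone (5α-H)
Conditions: Dess–Martin periodinane, NaHCO3, CH2Cl2, rt
Reagents that add atoms: none
Why: Dess–Martin oxidation of the secondary alcohol under buffered, non-basic conditions leaves the C5 centre next to the new ketone unepimerised.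

Step 8
Reactants: 10 6-ketone
Product: 13 keto lactone (9-oxo-19,6β-olide), via 6β-hydroxy ester 11 (not isolated), via ketal lactone 12 (not isolated)
Conditions: NaBH4, MeOH, 0 °C; then 2 M HCl, THF, 40 °C
Reagents that add atoms: none
Why: Borohydride reduction from the open α face (the β face is blocked by the axial C4 ester and C10 methyl) gives the axial 6β-alcohol, which sits 1,3-diaxial to the C19 ester and lactonises; aqueous acid then hydrolyses the ketal.

Step 9
Reactants: 13 keto lactone
Product: 14 Δ8-en-9-yl triflate
Conditions: KHMDS, THF, −78 °C; PhNTf2, −78 to 0 °C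
Reagents that add atoms: N-phenylbis(trifluoromethanesulfonimide) (O=S(=O)(N(c1ccccc1)S(=O)(=O)C(F)(F)F)C(F)(F)F)
Why: Enolisation is possible only toward C8 (C10 is quaternary and the lactone has no α-hydrogen), and O-sulfonylation of the potassium enolate gives the vinyl triflate.

Step 10
Reactants: 15 furan-3-carbaldehyde
Product: 16 3-vinylfuran
Conditions: Ph3PCH3Br, KOtBu, Et2O, 0 °C to rt
Reagents that add atoms: methyltriphenylphosphonium bromide (C[P+](c1ccccc1)(c1ccccc1)c1ccccc1.[Br-])
Why: Wittig methylenation of the aldehyde; the volatile olefin is used as a solution in the next step.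

Step 11
Reactants: 14 Δ8-en-9-yl triflate; 16 3-vinylfuran
Product: 18 Δ8 olefin carrying the 2-(furan-3-yl)ethyl chain at C9, via B-alkyl borane 17 (not isolated)
Conditions: 16, 9-BBN-H, THF, 0 °C to rt; then 14, Pd(dppf)Cl2 (5 mol %), AsPh3, Cs2CO3, DMF/H2O, 50 °C
Reagents that add atoms: none
Why: 9-BBN adds anti-Markovnikov to the vinyl group and the B-alkyl borane couples with the vinyl triflate (B-alkyl Suzuki–Miyaura coupling), forming the C9–C11 bond next to quaternary C10 without creating a stereocentre.

Step 12
Reactants: 18 Δ8 olefin
Product: 19 8α,9α-diol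
Conditions: OsO4 (5 mol %), N-methylmorpholine N-oxide, acetone/H2O, rt
Reagents that add atoms: N-methylmorpholine N-oxide (C[N+]1([O-])CCOCC1); water (O)
Why: Catalytic syn-dihydroxylation (Upjohn conditions) of the trisubstituted olefin from the α face, the β face being shielded by the axial C10 methyl and the lactone bridge; this sets C9 (O α, chain β) and a temporary 8α-carbinol, while the aromatic furan should react more slowly than the olefin.

Step 13
Reactants: 19 8α,9α-diol
Product: 20 9α-hydroxy-8-ketone
Conditions: Dess–Martin periodinane, NaHCO3, CH2Cl2, 0 °C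
Reagents that add atoms: none
Why: Dess–Martin oxidation converts the secondary 8-alcohol to the ketone; the tertiary 9-alcohol cannot be oxidised and the buffer protects the furan.

Step 14
Reactants: 20 9α-hydroxy-8-ketone
Product: 21 furan diol (8β-OH; 8α-Me; 9α-OH)
Conditions: MeMgBr, CeCl3, THF, −78 °C; aq. NH4Cl
Reagents that add atoms: methylmagnesium bromide (C[Mg]Br)
Why: 1,2-Addition of the weakly basic methylcerium reagent to the C8 ketone from the α face, since β-axial approach is blocked 1,3-diaxially by the C10 methyl and the lactone oxygen; this gives the 8β-hydroxy-8α-methyl centre, and the hindered lactone and the furan are inert at this temperature.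

Step 15
Reactants: 21 furan diol
Product: 24 target (13S)-9α,13-epoxy-8β-hydroxylabdane-19,6β:15,16-diolide, via γ-hydroxybutenolide 22 (not isolated), via butenolide 23 (not isolated)
Conditions: O2, hν (visible), 5,10,15,20-tetraphenylporphyrin (cat.), iPr2NEt, CH2Cl2, −78 °C; NaBH4, EtOH, 0 °C, then 1 M HCl; crude 23, 1-[3,5-bis(trifluoromethyl)phenyl]-3-[3,3-dimethyl-1-{[tris(4-methoxyphenyl)-λ5-phosphanylidene]amino}butan-2-yl]thiourea (10 mol %, antipode giving the (13S)-spiro-lactone), toluene, −20 °C
Reagents that add atoms: oxygen (O=O)
Why: Proposed new method: singlet oxygen adds [4+2] to the furan, the hindered amine removes the unhindered C15–H of the endoperoxide (Kornblum–DeLaMare fragmentation) to give γ-hydroxybutenolide 22, borohydride reduces its ring-opened aldehyde form and acid re-closes the lactone to butenolide 23 (C15=O, C13=C14), and the chiral iminophosphorane–thiourea base then deprotonates the C9 hydroxyl while hydrogen-bonding the lactone carbonyl so that O9 adds to C13. The closest known reactions are the photooxygenation–reduction of 3-alkylfurans to β-substituted butenolides, the base-mediated oxa-Michael closure of 9-hydroxy butenolides to 9,13-epoxy spiro-lactones, and the iminophosphorane-catalysed enantioselective intramolecular oxa-Michael addition of alcohols to unsaturated esters; what is untested is such a catalyst with a tertiary alcohol and a β,β-disubstituted butenolide. The only ring closed is the oxolane (O9–C9–C11–C12–C13), by 5-exo-trig attack, after the lactone ring carried as the furan has re-formed, so it is the last ring. The only new stereocentre is the spiro carbon C13, whose two faces the decalin hardly distinguishes because C8 and C10 flank C9 alike; the catalyst antipode is therefore the controlling element (reagent control), while C9 is already fixed. The step needs oxidation of the furan only, the carbonyl at C15 and not C16, attack by O9 and not O8, and kinetic rather than equilibrium control at C13. These are secured by the absence of any other π bond in 21, by the hindered base taking the proton remote from the alkyl chain, by the 5-exo geometry of the axial 9α-hydroxyl against the 6-exo path of the 8β-hydroxyl (shielded 1,3-diaxially by the C10 methyl and O6), and by low temperature and short contact time that outrun retro-oxa-Michael.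

**Compound list**

1 | 2-methylcyclohexane-1,3-dione | CC1C(=O)CCCC1=O | starting material
2 | acrolein (prop-2-enal) | C=CC=O | starting material
3 | 3-(1-methyl-2,6-dioxocyclohexyl)propanal | CC1(CCC=O)C(=O)CCCC1=O | intermediate
4 | ethyl 2-(triphenylphosphoranylidene)propanoate | CCOC(=O)C(C)=P(c1ccccc1)(c1ccccc1)c1ccccc1 | starting material
5 | ethyl (E)-2-methyl-5-(1-methyl-2,6-dioxocyclohexyl)pent-2-enoate | CCOC(=O)/C(C)=C/CCC1(C)C(=O)CCCC1=O | intermediate
6 | ethyl 8a-hydroxy-1,4a-dimethyl-5-oxodecahydronaphthalene-1-carboxylate, cis-fused (labdane locants: 4β-CO2Et, 4α-Me, 5β-OH, 10β-Me, 9-oxo) | CCOC(=O)[C@@]1(C)CCC[C@]2(C)C(=O)CCC[C@]12O | intermediate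
7 | ethyl 1,4a-dimethyl-5-oxo-1,2,3,4,4a,5,6,7-octahydronaphthalene-1-carboxylate (4β-CO2Et, 4α-Me, 10β-Me, Δ5, 9-oxo) | CCOC(=O)[C@@]1(C)CCC[C@]2(C)C(=O)CCC=C12 | intermediate
8 | 9,9-ethylenedioxy ketal of 7 | CCOC(=O)[C@@]1(C)CCC[C@]2(C)C3(OCCO3)CCC=C12 | intermediate
9 | 6α-hydroxy-5α-H ester ketal (trans-decalin) | CCOC(=O)[C@@]1(C)CCC[C@]2(C)C3(OCCO3)CC[C@H](O)[C@@H]12 | intermediate
10 | 6-oxo-5α-H ester ketal | CCOC(=O)[C@@]1(C)CCC[C@]2(C)C3(OCCO3)CCC(=O)[C@@H]12 | intermediate
11 | 6β-hydroxy-5α-H ester ketal | CCOC(=O)[C@@]1(C)CCC[C@]2(C)C3(OCCO3)CC[C@@H](O)[C@@H]12 | intermediate (not isolated)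
12 | 9,9-ethylenedioxy-19,6β-lactone | C1C[C@H]2OC(=O)[C@@]3(C)CCC[C@@](C)([C@@H]23)C14OCCO4 | intermediate (not isolated)
13 | keto lactone: 9-oxo-14,15,16,17-tetranor... bicyclic core, 4α,10β-dimethyl-9-oxo-trans-decalin-19,6β-olide | C1C[C@H]2OC(=O)[C@@]3(C)CCC[C@@](C)([C@@H]23)C1=O | intermediate
14 | Δ8-en-9-yl trifluoromethanesulfonate of 13 | C1C[C@H]2OC(=O)[C@@]3(C)CCC[C@@](C)([C@@H]23)C=1OS(=O)(=O)C(F)(F)F | intermediate
15 | furan-3-carbaldehyde | O=Cc1ccoc1 | starting material
16 | 3-vinylfuran | C=Cc1ccoc1 | intermediate
17 | 9-[2-(furan-3-yl)ethyl]-9-borabicyclo[3.3.1]nonane | C(Cc1ccoc1)B1C2CCCC1CCC2 | intermediate (not isolated)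
18 | 9-[2-(furan-3-yl)ethyl]-Δ8-ene-19,6β-olide (17-nor) | C1C[C@H]2OC(=O)[C@@]3(C)CCC[C@@](C)([C@@H]23)C=1CCc1ccoc1 | intermediate
19 | 8α,9α-dihydroxy-9β-[2-(furan-3-yl)ethyl]-19,6β-olide (17-nor) | O[C@@H]1C[C@H]2OC(=O)[C@@]3(C)CCC[C@@](C)([C@@H]23)[C@@]1(O)CCc1ccoc1 | intermediate
20 | 9α-hydroxy-8-oxo-9β-[2-(furan-3-yl)ethyl]-19,6β-olide (17-nor) | O=C1C[C@H]2OC(=O)[C@@]3(C)CCC[C@@](C)([C@@H]23)[C@@]1(O)CCc1ccoc1 | intermediate
21 | 15,16-epoxy-8β,9α-dihydroxylabda-13(16),14-dien-19,6β-olide (8α-methyl furan diol) | C[C@]1(O)C[C@H]2OC(=O)[C@@]3(C)CCC[C@@](C)([C@@H]23)[C@@]1(O)CCc1ccoc1 | intermediate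
22 | 8β,9α,16-trihydroxylabd-13-ene-19,6β:15,16-diolide (γ-hydroxybutenolide, C16 epimers) | C[C@]1(O)C[C@H]2OC(=O)[C@@]3(C)CCC[C@@](C)([C@@H]23)[C@@]1(O)CCC1=CC(=O)OC1O | intermediate (not isolated)
23 | 8β,9α-dihydroxylabd-13-ene-19,6β:15,16-diolide (butenolide) | C[C@]1(O)C[C@H]2OC(=O)[C@@]3(C)CCC[C@@](C)([C@@H]23)[C@@]1(O)CCC1=CC(=O)OC1 | intermediate (not isolated)
24 | (13S)-9α,13-epoxy-8β-hydroxylabdane-19,6β:15,16-diolide | C[C@]1(O)C[C@H]2OC(=O)[C@@]3(C)CCC[C@@](C)([C@@H]23)[C@@]12CC[C@]1(COC(=O)C1)O2 | target

**Count**

Total steps: 15. Longest linear sequence: 14 (steps 1–9 and 11–15; step 10 is the side branch).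

**Three steps most likely to fail**

1. Step 15 (Proposed new method). The process at risk is loss of catalyst control through uncatalysed or reversible oxa-Michael addition, which would give poor facial selectivity at C13; the crude stream may also deactivate the catalyst. The fallback uses known chemistry, sets out from 21 and returns at 24. The sequence is run stepwise: photooxygenation and borohydride reduction with isolation of butenolide 23, then cyclisation with DBU in CH2Cl2 under equilibrium control. This is expected to give 24 together with the (13R)-spiro-lactone F1. The two are separated by chromatography or crystallisation, and F1 is re-exposed to DBU, which re-opens it to 23 by retro-oxa-Michael and re-closes it, so material is funnelled to 24.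

2. Step 3. The process at risk is insufficient enantio- or diastereoselection in the desymmetrising aldol, or competing 1,2-reduction of a ring ketone. The fallback sets out from 5 and returns at 6, and separates the two tasks. Asymmetric transfer hydrogenation with RuCl(p-cymene)[(S,S)-TsDPEN] and HCO2H/Et3N desymmetrises the dione to the hydroxy ketone enoate F2 and fixes C10. The single remaining ketone then undergoes substrate-controlled reductive aldol cyclisation with stoichiometric [(Ph3P)CuH]6 to the diol ester F3. Dess–Martin oxidation of its secondary carbinol, whose configuration is of no consequence, gives 6.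

3. Step 11. The process at risk is slow transmetalation and β-hydride elimination at the hindered triflate next to quaternary C10, or protodeboronation of the borane.

**Further compounds**

F1 | step 15 | (13R)-9α,13-epoxy-8β-hydroxylabdane-19,6β:15,16-diolide (C13 epimer of 24) | C[C@]1(O)C[C@H]2OC(=O)[C@@]3(C)CCC[C@@](C)([C@@H]23)[C@@]12CC[C@@]1(COC(=O)C1)O2
F2 | step 3 | ethyl (E)-5-(2-hydroxy-1-methyl-6-oxocyclohexyl)-2-methylpent-2-enoate (hydroxyl cis to the ring methyl) | CCOC(=O)/C(C)=C/CC[C@@]1(C)C(=O)CCC[C@@H]1O
F3 | step 3 | ethyl 5,8a-dihydroxy-1,4a-dimethyldecahydronaphthalene-1-carboxylate (9β-hydroxy analogue of 6) | CCOC(=O)[C@@]1(C)CCC[C@]2(C)[C@@H](O)CCC[C@]12O
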